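The route builds ring A instead of coupling two arenes. The benzo ring of the isocoumarin carries oxygen at C6 (OH) and C8 (OAr) in a meta relation, the lactone carbonyl carbon on C8a and C4 on C4a, the pattern that a vinylketene and an ynol ether produce. Irradiating a methacryloyl-derived diazo keto ester with the ethynyl ether of ring B should form C6–C7, C8–C8a and C5–C6 and close ring A in one operation, the crowded diaryl ether oxygen being already in place on the alkyne. That alkyne is protected 5-ethynyloxyolivetolic acid, its carboxyl a tert-butyl ester that tolerates organolithium bases.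

Key step: step 9

Numbering: ring A and the pyranone use isocoumarin numbering (C1 lactone carbonyl, C3 pentyl-bearing, C4, C4a, C5 to C8, C8a). Ring B is numbered as in olivetolic acid (C1' carboxyl-bearing, C2' and C4' oxygenated, C5' ether oxygen, C6' pentyl-bearing).
Assumption: the target has no stereocentre, so stereochemistry matters only for the E double bond of the dichlorovinyl ether and for transient racemic intermediates.

Step 1
Reactants: 1 olivetol (5-pentylbenzene-1,3-diol)
Product: 2 4,6-dibromo-5-pentylbenzene-1,3-diol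
Conditions: Br2 (2.0 equiv), CH2Cl2, −15 to 0 °C
Reagents that add atoms: bromine, BrBr
Why: Electrophilic aromatic bromination; C4 and C6 are each ortho to one hydroxyl and para to the other and react ahead of C2, which lies between the two hydroxyls, so two equivalents should stop at the symmetrical dibromide flanking the pentyl chain.

Step 2
Reactants: 2 4,6-dibromo-5-pentylbenzene-1,3-diol
Product: 3 1,5-bis(benzyloxy)-2,4-dibromo-3-pentylbenzene
Conditions: BnBr (2.3 equiv), K2CO3, DMF, 50 °C
Reagents that add atoms: benzyl bromide, BrCc1ccccc1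
Why: Williamson ether synthesis; aryl benzyl ethers withstand organolithium reagents at −78 °C and are removed together in the last step.

Step 3
Reactants: 3 1,5-bis(benzyloxy)-2,4-dibromo-3-pentylbenzene
Product: 5 tert-butyl 2,4-bis(benzyloxy)-5-bromo-6-pentylbenzoate, via aryllithium 4 (not isolated)
Conditions: n-BuLi (1.0 equiv), THF, −78 °C; transferred into Boc2O (1.5 equiv), THF, −78 °C to rt; H2O
Reagents that add atoms: di-tert-butyl dicarbonate, CC(C)(C)OC(=O)OC(=O)OC(C)(C)C
Why: Bromine–lithium exchange followed by acylation of the aryllithium with Boc2O; the two bromines of 3 are equivalent by symmetry, so one equivalent of n-BuLi differentiates C1' from C5' without a regiochemical question, and the doubly ortho-substituted tert-butyl ester is too shielded to react again.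

Step 4
Reactants: 5 tert-butyl 2,4-bis(benzyloxy)-5-bromo-6-pentylbenzoate
Product: 8 tert-butyl 2,4-bis(benzyloxy)-5-hydroxy-6-pentylbenzoate, via aryllithium 6 (not isolated), via dimethyl boronate 7 (not isolated)
Conditions: n-BuLi (1.05 equiv), THF, −78 °C; B(OMe)3, −78 to 0 °C; 30% aq H2O2, 0 °C to rt
Reagents that add atoms: hydrogen peroxide, OO
Why: Lithiation–borylation–oxidation (bromine–lithium exchange, borate capture, hydroperoxide-induced carbon-to-oxygen migration); exchange at −78 °C is much faster than addition of n-BuLi to the flanked tert-butyl ester.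

Step 5
Reactants: 8 tert-butyl 2,4-bis(benzyloxy)-5-hydroxy-6-pentylbenzoate; 9 trichloroethylene
Product: 11 tert-butyl 2,4-bis(benzyloxy)-5-{[(E)-1,2-dichloroethenyl]oxy}-6-pentylbenzoate, via dichloroacetylene 10 (not isolated)
Conditions: K2CO3 (3 equiv), DMF, 70 °C
Reagents that add atoms: none
Why: Base-induced dehydrochlorination of 9 followed by nucleophilic anti addition of the phenoxide to the haloalkyne, which sets the E geometry; the slim linear electrophile should be reached even by a 2,6-disubstituted phenoxide.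

Step 6
Reactants: 11 tert-butyl 2,4-bis(benzyloxy)-5-{[(E)-1,2-dichloroethenyl]oxy}-6-pentylbenzoate
Product: 14 tert-butyl 2,4-bis(benzyloxy)-5-(ethynyloxy)-6-pentylbenzoate, via chloroethynyl ether 12 (not isolated), via lithium acetylide 13 (not isolated)
Conditions: n-BuLi (2.3 equiv), THF, −78 to −40 °C; H2O, −78 °C; rapid filtration through Et3N-deactivated silica, kept cold and used at once
Reagents that add atoms: none
Why: Standard conversion of a dichlorovinyl ether into an ynol ether (elimination of HCl, chlorine–lithium exchange, protonation); the tert-butyl ester offers neither an acidic O–CH nor an accessible carbonyl, and the two ortho groups of ring B should slow polymerisation of the aryl ynol ether.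

Step 7
Reactants: 15 methacryloyl chloride; 16 potassium methyl malonate (KO2CCH2CO2Me)
Product: 18 methyl 4-methyl-3-oxopent-4-enoate, via acylmalonic half ester 17 (not isolated)
Conditions: 16 (2 equiv), MgCl2, Et3N, MeCN, 15 °C; 15, 0 °C to rt; cold 1 M HCl; trace BHT, carried on crude
Reagents that add atoms: none
Why: Decarboxylative Claisen condensation (C-acylation of the chelated magnesium enolate of a malonic half ester, then loss of CO2); the acid chloride should be attacked faster than the α-methyl-substituted enone accepts a conjugate addition.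

Step 8
Reactants: 18 methyl 4-methyl-3-oxopent-4-enoate
Product: 19 methyl 2-diazo-4-methyl-3-oxopent-4-enoate
Conditions: 4-acetamidobenzenesulfonyl azide (1.1 equiv), Et3N, MeCN, 0 °C
Reagents that add atoms: 4-acetamidobenzenesulfonyl azide, CC(=O)Nc1ccc(cc1)S(=O)(=O)N=[N+]=[N-]
Why: Regitz diazo transfer to an active methylene compound; it is fast at 0 °C and blocks the nucleophilic carbon, so that 19 can no longer add to its own enone.

Step 9
Reactants: 14 tert-butyl 2,4-bis(benzyloxy)-5-(ethynyloxy)-6-pentylbenzoate; 19 methyl 2-diazo-4-methyl-3-oxopent-4-enoate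
Product: 24 methyl 2-[4,6-bis(benzyloxy)-3-(tert-butoxycarbonyl)-2-pentylphenoxy]-4-hydroxy-6-methylbenzoate, via vinylketene 20 (not isolated), via vinylcyclobutenone 21 (not isolated), via dienylketene 22 (not isolated), via cyclohexadienone 23 (not isolated)
Conditions: 19 (1.5 equiv, added slowly), hν (300 nm, Pyrex), degassed CH2Cl2, 20 °C; solvent change to PhMe, 110 °C
Reagents that add atoms: none
Why: Proposed new method: light expels N2 from 19 and the isopropenyl group shifts to the diazo carbon (Wolff rearrangement) to give the electron-poor vinylketene 20, whose carbonyl carbon (future C6) is attacked by the nucleophilic terminal carbon of ynol ether 14 (C7) while its α-carbon (C8a) bonds to the oxygen-bearing alkyne carbon (C8), a (2+2) cycloaddition that gives 4-vinylcyclobutenone 21. Light or the later heating opens 21 in a four-electron conrotatory process to (Z)-dienylketene 22, and ring A, the only ring that remains in the product, closes by six-electron disrotatory electrocyclisation of ketene carbon C6 onto the isopropenyl CH2 (C5), after which dienone 23 tautomerises to phenol 24. The closest known reaction type is the Danheiser benzannulation of photochemically generated vinylketenes with alkoxy- and silyloxyalkynes, and what goes beyond it is the ester on the ketene α-carbon (a 2-diazo-1,3-dicarbonyl precursor) and an aryl instead of an alkyl or silyl ynol ether. No stereocentre is created in 24, since the quaternary carbon of racemic 21 ends as sp2 C8a. The step needs regioselectivity in the (2+2) event, which the polarised C≡C–O unit secures (helped by the two ortho groups of ring B, which twist the arene away from the ether oxygen and leave its lone pair to the triple bond), and periselectivity over hetero-(4+2) addition through the ester C=O, which is expected because an ester oxygen is a weak heterodiene terminus. Cyclobutenone opening is reversible, so a rotamer that turns the ester inward can return and only the irreversible aromatisation drains the equilibrium, and an aryl ynol ether has no β-hydrogen and cannot fragment by a retro-ene path.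

Step 10
Reactants: 24 methyl 2-[4,6-bis(benzyloxy)-3-(tert-butoxycarbonyl)-2-pentylphenoxy]-4-hydroxy-6-methylbenzoate
Product: 25 methyl 4-(benzyloxy)-2-[4,6-bis(benzyloxy)-3-(tert-butoxycarbonyl)-2-pentylphenoxy]-6-methylbenzoate
Conditions: BnBr (1.2 equiv), K2CO3, DMF, rt
Reagents that add atoms: benzyl bromide, BrCc1ccccc1
Why: Williamson ether synthesis on the only free, unhindered phenol; it removes the acidic proton before the amide base is used.

Step 11
Reactants: 26 hexanoyl chloride
Product: 27 N-methoxy-N-methylhexanamide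
Conditions: MeNH(OMe)·HCl, Et3N (2.2 equiv), CH2Cl2, 0 °C to rt
Reagents that add atoms: N,O-dimethylhydroxylamine hydrochloride, CNOC.Cl
Why: N-acylation of an amine by an acid chloride (Weinreb amide formation), giving an acyl donor that cannot react twice.

Step 12
Reactants: 25 methyl 4-(benzyloxy)-2-[4,6-bis(benzyloxy)-3-(tert-butoxycarbonyl)-2-pentylphenoxy]-6-methylbenzoate; 27 N-methoxy-N-methylhexanamide
Product: 30 methyl 4-(benzyloxy)-2-[4,6-bis(benzyloxy)-3-(tert-butoxycarbonyl)-2-pentylphenoxy]-6-(2-oxoheptyl)benzoate, via benzylic lithium 28 (not isolated), via tetrahedral adduct 29 (not isolated)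
Conditions: LiN(i-Pr)2 (1.3 equiv), THF, −78 °C, 15 min; 27 (1.6 equiv), −78 °C; AcOH, −78 °C
Reagents that add atoms: none
Why: Lateral lithiation of an ortho-toluate and Weinreb ketone synthesis; the ring A methyl is the only primary benzylic C–H conjugated with an ester that can become coplanar, whereas the ring B pentyl CH2 is secondary and wedged between the tert-butyl ester and the aryloxy group, and chelated adduct 29 releases the ketone only on quenching, so that neither over-addition nor proton return from the product should occur.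

Step 13
Reactants: 30 methyl 4-(benzyloxy)-2-[4,6-bis(benzyloxy)-3-(tert-butoxycarbonyl)-2-pentylphenoxy]-6-(2-oxoheptyl)benzoate
Product: 31 tert-butyl 2,4-bis(benzyloxy)-5-{[6-(benzyloxy)-1-oxo-3-pentyl-1H-isochromen-8-yl]oxy}-6-pentylbenzoate
Conditions: DBU (0.3 equiv), 4 Å MS, PhMe, 100 °C
Reagents that add atoms: none
Why: Base-catalysed enol lactonisation (6-exo-trig O-acylation of the conjugated benzylic enolate by the neighbouring ester), the closure known as the unwanted isocoumarin formation of 2-(2-oxoalkyl)resorcylates; trapping methanol on the sieves drives it and the absence of acid spares the tert-butyl ester.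

Step 14
Reactants: 31 tert-butyl 2,4-bis(benzyloxy)-5-{[6-(benzyloxy)-1-oxo-3-pentyl-1H-isochromen-8-yl]oxy}-6-pentylbenzoate
Product: 33 2,4-bis(benzyloxy)-5-{[6-(benzyloxy)-1-oxo-3-pentyl-1H-isochromen-8-yl]oxy}-6-pentylbenzoic acid, via trimethylsilyl ester 32 (not isolated)
Conditions: Me3SiOTf (3 equiv), 2,6-lutidine (4.5 equiv), CH2Cl2, 0 °C to rt; aq citric acid
Reagents that add atoms: none
Why: Silyl triflate-mediated tert-butyl ester cleavage (carbonyl O-silylation, loss of isobutene, hydrolysis of the silyl ester); the buffered aprotic medium avoids protodecarboxylation of the electron-rich acid and acid-induced benzyl migration.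

Step 15
Reactants: 33 2,4-bis(benzyloxy)-5-{[6-(benzyloxy)-1-oxo-3-pentyl-1H-isochromen-8-yl]oxy}-6-pentylbenzoic acid
Product: 34 2,4-dihydroxy-5-[(6-hydroxy-1-oxo-3-pentyl-1H-isochromen-8-yl)oxy]-6-pentylbenzoic acid (target)
Conditions: H2 (1 atm), 10% Pd/C, EtOAc/THF, rt, stopped after uptake of three equivalents
Reagents that add atoms: none
Why: Catalytic hydrogenolysis of three aryl benzyl ethers; O-benzyl cleavage should be much faster than saturation of the trisubstituted C3–C4 double bond of the conjugated pyranone, and the neutral medium at room temperature should prevent both decarboxylation of the 2,4-dihydroxybenzoic acid and opening of the enol lactone by the freed C4' hydroxyl.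

Compound list
1 | olivetol (5-pentylbenzene-1,3-diol) | CCCCCc1cc(O)cc(O)c1 | starting material
2 | 4,6-dibromo-5-pentylbenzene-1,3-diol | CCCCCc1c(Br)c(O)cc(O)c1Br | intermediate
3 | 1,5-bis(benzyloxy)-2,4-dibromo-3-pentylbenzene | CCCCCc1c(Br)c(OCc2ccccc2)cc(OCc2ccccc2)c1Br | intermediate
4 | [2,4-bis(benzyloxy)-5-bromo-6-pentylphenyl]lithium | CCCCCc1c(Br)c(OCc2ccccc2)cc(OCc2ccccc2)c1[Li] | intermediate
5 | tert-butyl 2,4-bis(benzyloxy)-5-bromo-6-pentylbenzoate | CCCCCc1c(Br)c(OCc2ccccc2)cc(OCc2ccccc2)c1C(=O)OC(C)(C)C | intermediate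
6 | tert-butyl 2,4-bis(benzyloxy)-5-lithio-6-pentylbenzoate | CCCCCc1c([Li])c(OCc2ccccc2)cc(OCc2ccccc2)c1C(=O)OC(C)(C)C | intermediate
7 | tert-butyl 2,4-bis(benzyloxy)-5-(dimethoxyboranyl)-6-pentylbenzoate | CCCCCc1c(B(OC)OC)c(OCc2ccccc2)cc(OCc2ccccc2)c1C(=O)OC(C)(C)C | intermediate
8 | tert-butyl 2,4-bis(benzyloxy)-5-hydroxy-6-pentylbenzoate (ring B phenol) | CCCCCc1c(O)c(OCc2ccccc2)cc(OCc2ccccc2)c1C(=O)OC(C)(C)C | intermediate
9 | trichloroethylene | ClC=C(Cl)Cl | starting material
10 | dichloroacetylene | ClC#CCl | intermediate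
11 | tert-butyl 2,4-bis(benzyloxy)-5-{[(E)-1,2-dichloroethenyl]oxy}-6-pentylbenzoate | CCCCCc1c(O/C(Cl)=C\Cl)c(OCc2ccccc2)cc(OCc2ccccc2)c1C(=O)OC(C)(C)C | intermediate
12 | tert-butyl 2,4-bis(benzyloxy)-5-[(chloroethynyl)oxy]-6-pentylbenzoate | CCCCCc1c(OC#CCl)c(OCc2ccccc2)cc(OCc2ccccc2)c1C(=O)OC(C)(C)C | intermediate
13 | tert-butyl 2,4-bis(benzyloxy)-5-[(lithioethynyl)oxy]-6-pentylbenzoate | CCCCCc1c(OC#C[Li])c(OCc2ccccc2)cc(OCc2ccccc2)c1C(=O)OC(C)(C)C | intermediate
14 | tert-butyl 2,4-bis(benzyloxy)-5-(ethynyloxy)-6-pentylbenzoate | C#COc1c(OCc2ccccc2)cc(OCc2ccccc2)c(C(=O)OC(C)(C)C)c1CCCCC | intermediate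
15 | methacryloyl chloride | CC(=C)C(Cl)=O | starting material
16 | potassium methyl malonate (potassium 3-methoxy-3-oxopropanoate) | COC(=O)CC(=O)[O-].[K+] | starting material
17 | 2-(methoxycarbonyl)-4-methyl-3-oxopent-4-enoic acid (racemic) | COC(=O)C(C(O)=O)C(=O)C(C)=C | intermediate
18 | methyl 4-methyl-3-oxopent-4-enoate | COC(=O)CC(=O)C(C)=C | intermediate
19 | methyl 2-diazo-4-methyl-3-oxopent-4-enoate | COC(=O)C(=[N+]=[N-])C(=O)C(C)=C | intermediate
20 | methyl 3-methyl-2-(oxomethylidene)but-3-enoate, the (methoxycarbonyl)(isopropenyl)ketene | COC(=O)C(=C=O)C(C)=C | intermediate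
21 | methyl 2-[4,6-bis(benzyloxy)-3-(tert-butoxycarbonyl)-2-pentylphenoxy]-4-oxo-1-(prop-1-en-2-yl)cyclobut-2-ene-1-carboxylate (racemic) | COC(=O)C1(C(C)=C)C(=O)C=C1Oc2c(OCc3ccccc3)cc(OCc3ccccc3)c(C(=O)OC(C)(C)C)c2CCCCC | intermediate
22 | methyl (Z)-3-[4,6-bis(benzyloxy)-3-(tert-butoxycarbonyl)-2-pentylphenoxy]-5-oxo-2-(prop-1-en-2-yl)penta-2,4-dienoate (ketenyl and isopropenyl groups cis) | O=C=C/C(Oc1c(OCc2ccccc2)cc(OCc2ccccc2)c(C(=O)OC(C)(C)C)c1CCCCC)=C(\C(C)=C)C(=O)OC | intermediate
23 | methyl 6-[4,6-bis(benzyloxy)-3-(tert-butoxycarbonyl)-2-pentylphenoxy]-2-methyl-4-oxocyclohexa-1,5-diene-1-carboxylate | COC(=O)C1=C(C)CC(=O)C=C1Oc2c(OCc3ccccc3)cc(OCc3ccccc3)c(C(=O)OC(C)(C)C)c2CCCCC | intermediate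
24 | methyl 2-[4,6-bis(benzyloxy)-3-(tert-butoxycarbonyl)-2-pentylphenoxy]-4-hydroxy-6-methylbenzoate | COC(=O)c1c(C)cc(O)cc1Oc2c(OCc3ccccc3)cc(OCc3ccccc3)c(C(=O)OC(C)(C)C)c2CCCCC | intermediate
25 | methyl 4-(benzyloxy)-2-[4,6-bis(benzyloxy)-3-(tert-butoxycarbonyl)-2-pentylphenoxy]-6-methylbenzoate | COC(=O)c1c(C)cc(OCc2ccccc2)cc1Oc2c(OCc3ccccc3)cc(OCc3ccccc3)c(C(=O)OC(C)(C)C)c2CCCCC | intermediate
26 | hexanoyl chloride | CCCCCC(Cl)=O | starting material
27 | N-methoxy-N-methylhexanamide | CCCCCC(=O)N(C)OC | intermediate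
28 | laterally lithiated 25 (CH2Li on ring A in place of CH3) | COC(=O)c1c(C[Li])cc(OCc2ccccc2)cc1Oc2c(OCc3ccccc3)cc(OCc3ccccc3)c(C(=O)OC(C)(C)C)c2CCCCC | intermediate
29 | lithium alkoxide adduct of 28 and 27 (racemic hemiaminal) | CCCCCC(O[Li])(N(C)OC)Cc1cc(OCc2ccccc2)cc(Oc2c(OCc3ccccc3)cc(OCc3ccccc3)c(C(=O)OC(C)(C)C)c2CCCCC)c1C(=O)OC | intermediate
30 | methyl 4-(benzyloxy)-2-[4,6-bis(benzyloxy)-3-(tert-butoxycarbonyl)-2-pentylphenoxy]-6-(2-oxoheptyl)benzoate | CCCCCC(=O)Cc1cc(OCc2ccccc2)cc(Oc2c(OCc3ccccc3)cc(OCc3ccccc3)c(C(=O)OC(C)(C)C)c2CCCCC)c1C(=O)OC | intermediate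
31 | tert-butyl 2,4-bis(benzyloxy)-5-{[6-(benzyloxy)-1-oxo-3-pentyl-1H-isochromen-8-yl]oxy}-6-pentylbenzoate | CCCCCc1cc2cc(OCc3ccccc3)cc(Oc3c(OCc4ccccc4)cc(OCc4ccccc4)c(C(=O)OC(C)(C)C)c3CCCCC)c2c(=O)o1 | intermediate
32 | trimethylsilyl 2,4-bis(benzyloxy)-5-{[6-(benzyloxy)-1-oxo-3-pentyl-1H-isochromen-8-yl]oxy}-6-pentylbenzoate | CCCCCc1cc2cc(OCc3ccccc3)cc(Oc3c(OCc4ccccc4)cc(OCc4ccccc4)c(C(=O)O[Si](C)(C)C)c3CCCCC)c2c(=O)o1 | intermediate
33 | 2,4-bis(benzyloxy)-5-{[6-(benzyloxy)-1-oxo-3-pentyl-1H-isochromen-8-yl]oxy}-6-pentylbenzoic acid | CCCCCc1cc2cc(OCc3ccccc3)cc(Oc3c(OCc4ccccc4)cc(OCc4ccccc4)c(C(=O)O)c3CCCCC)c2c(=O)o1 | intermediate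
34 | 2,4-dihydroxy-5-[(6-hydroxy-1-oxo-3-pentyl-1H-isochromen-8-yl)oxy]-6-pentylbenzoic acid (CNP0439913.0) | CCCCCc1cc2cc(O)cc(Oc3c(O)cc(O)c(C(=O)O)c3CCCCC)c2c(=O)o1 | target

Total step count: 15.
Longest linear sequence: 12 (steps 1 to 6, 9, 10, 12 to 15).

Steps most likely to fail

1. Step 9.
- What may go wrong:
  - The Wolff shift may lose out to carbene-type reactions of the excited diazo compound.
  - The ketene may be used up by dimerisation, or the first-formed zwitterion may close through the ester oxygen instead of through carbon.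
  - Opening of the cyclobutenone may turn the ester rather than the isopropenyl group inward.
  - Surplus ketene may acylate the new phenol.
- Fallback: known cross-coupling chemistry makes the diaryl ether instead. It sets out from phenol 8 and comes back at 25. Commercial methyl orsellinate F1 is benzylated selectively at the non-chelated 4-hydroxyl (BnBr, K2CO3, acetone) to methyl 4-(benzyloxy)-2-hydroxy-6-methylbenzoate F2. Tf2O and pyridine convert this into aryl triflate F3. A Buchwald–Hartwig diaryl ether coupling of 8 with the ester-activated, mono-ortho-substituted triflate (Pd2(dba)3, t-BuXPhos, K3PO4, PhMe, 100 °C) should give 25 directly, so that steps 5 to 10 are bypassed.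

2. Step 6.
- What may go wrong:
  - n-BuLi may metalate benzylic positions or add to the ester in competition with elimination and exchange.
  - The terminal ynol ether may hydrate or polymerise during isolation.
- Fallback: an organolithium-free route sets out from 8 and comes back at 14. Chan–Lam O-vinylation (Cu(OAc)2, 2,4,6-trivinylcyclotriboroxane–pyridine complex, pyridine, CH2Cl2, air) gives aryl vinyl ether F4. Addition of Br2 at −78 °C gives 1,2-dibromoethyl ether F5. One equivalent of KOt-Bu removes the labile α-bromide as HBr to give (Z)-2-bromovinyl ether F6. Anti elimination with KN(SiMe3)2 (2.2 equiv, THF, −78 °C) and quenching with water then gives 14.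

3. Step 7.
- What may go wrong:
  - The malonate enolate, or the enol of the product, may add to the isopropenyl ketone in conjugate fashion.
  - Radical polymerisation may occur on concentration and erode the keto ester before diazo transfer.
- Fallback: the double bond is masked until the nucleophilic carbon is blocked. The fallback sets out from 15 and comes back at 19. Dry HCl adds to 15 to give 3-chloro-2-methylpropanoyl chloride F7. The same magnesium malonate acylation with 16 gives methyl 5-chloro-4-methyl-3-oxopentanoate F8. Regitz diazo transfer gives methyl 5-chloro-2-diazo-4-methyl-3-oxopentanoate F9. E1cB loss of HCl with Et3N at room temperature unveils the isopropenyl ketone of 19.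

Further compounds
F1 | step 9 | methyl 2,4-dihydroxy-6-methylbenzoate (methyl orsellinate, commercial) | COC(=O)c1c(C)cc(O)cc1O
F2 | step 9 | methyl 4-(benzyloxy)-2-hydroxy-6-methylbenzoate | COC(=O)c1c(C)cc(OCc2ccccc2)cc1O
F3 | step 9 | methyl 4-(benzyloxy)-6-methyl-2-{[(trifluoromethyl)sulfonyl]oxy}benzoate | COC(=O)c1c(C)cc(OCc2ccccc2)cc1OS(=O)(=O)C(F)(F)F
F4 | step 6 | tert-butyl 2,4-bis(benzyloxy)-5-(ethenyloxy)-6-pentylbenzoate | C=COc1c(OCc2ccccc2)cc(OCc2ccccc2)c(C(=O)OC(C)(C)C)c1CCCCC
F5 | step 6 | tert-butyl 2,4-bis(benzyloxy)-5-(1,2-dibromoethoxy)-6-pentylbenzoate (racemic) | BrCC(Br)Oc1c(OCc2ccccc2)cc(OCc2ccccc2)c(C(=O)OC(C)(C)C)c1CCCCC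
F6 | step 6 | tert-butyl 2,4-bis(benzyloxy)-5-{[(Z)-2-bromoethenyl]oxy}-6-pentylbenzoate | Br/C=C\Oc1c(OCc2ccccc2)cc(OCc2ccccc2)c(C(=O)OC(C)(C)C)c1CCCCC
F7 | step 7 | 3-chloro-2-methylpropanoyl chloride (racemic) | CC(CCl)C(Cl)=O
F8 | step 7 | methyl 5-chloro-4-methyl-3-oxopentanoate (racemic) | COC(=O)CC(=O)C(C)CCl
F9 | step 7 | methyl 5-chloro-2-diazo-4-methyl-3-oxopentanoate (racemic) | COC(=O)C(=[N+]=[N-])C(=O)C(C)CCl
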